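(The readings were computed on assumed constants; the scatter is artificial.)

Per hour is the unit of the number this meeting wanted: how fast G, once made, goes again.

| setting | Wednesday's | Monday's | flask |
|---|---|---|---|
| L | 0.047 M | 0.047 M | 0.047 M |
| E | 0.0423 M | 0.0423 M | 0.0423 M |
| Q | 1.1 mM | 1.7 mM | 2.3 mM |
| remark | run made earlier | run made earlier |  |
| time |  |  | 25 h |

- Wednesday's (time / h: G / %, L / %): 0.500: 10, 87; 1.33: 18, 77; 4.00: 13, 68; 10.0: 6, 64; 25.0: 3, 62
- Monday's (time / h: G / %, L / %): 0.500: 11, 83; 1.33: 17, 77; 4.00: 18, 68; 10.0: 10, 65; 25.0: 1, 62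

(standard deviation of a reading: 1.5 percentage points)

* time, not beyond 25 h, at which the flask holds most G
* the amount of G, in percent of the L charged, at that time
* the first time at which G reaches 8.6%, in the same percent



I opened with the late readings. Between 4.00 h and 10.0 h, G fell at 0.129 h⁻¹ in Wednesday's run, with [Q] = 1.1 mM, and at 0.0980 h⁻¹ in Monday's, with [Q] = 1.7 mM. With 1.5 percentage points of scatter on a reading of 6%, I could not tell these apart, so I took their mean, 0.113 h⁻¹, as the loss constant λ, the pseudo-first-order share of G that goes per hour.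

I then argued that the peak is a crossing: G rises while its making exceeds λ[G], and falls afterwards. Both runs read 77% of L at 1.33 h and 62% at 25.0 h. A hyperbola through these points gives τ = 0.867 h, the time by which half of the eventual loss of L has happened. If G takes a fixed share of the L lost, and its own losses are ignored while it builds, that share cancels and the crossing obeys t(t + τ) = τ/λ. For the new flask, with [Q] = 2.3 mM, I reckoned 2.37 h.

The author of the forecast differed, holding that “More Q keeps G high for longer”, and put the peak at 3.4 h, with 21.5% of G, and 8.6% reached at 0.36 h.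

The flask peaks at 2.20 h with 17.2% of G, and reaches 8.6% at 0.389 h.

    2 E → Z (k = 9.55 M⁻¹ h⁻¹)
    L + E ⇌ J (K = 1100 M⁻¹, k = 2.41 M⁻¹ h⁻¹)
    G → X (k = 0.0902 h⁻¹)
    L + E ⇌ G (K = 40.8 M⁻¹, k = 7.33 M⁻¹ h⁻¹)
    G + Q ⇌ J + Q, rate k5*[Q]*[G] forward; the back reaction follows from the equilibrium constant (k = 13.0 M⁻¹ h⁻¹)

At 2.20 h the flask also holds 9.35% of J. From 5.35% of G at 12.5 h, λ gives 1.30% at 25.0 h, and the flask holds 1.54%. In the neighbour charged with 0.011 M of E, G goes from its best of 6.85% to 0.739% at 25.0 h, a fall that takes 19.7 h at λ.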